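**Retrosynthetic overview**

1. Target 24 ← acetoxy-ketone vinyl epoxide 22 + angelic acid 23: the trans-diaxial 5α-angelate/6β-alcohol pair comes from axial carboxylate attack at the allylic C5 of a 5β,6β-epoxide beside the C4 exomethylene. 22 ← α-ketol 21 ← dialdehyde 20 by an NHC-catalysed benzoin that forms C1–C2, so the five-membered ring is made second.
2. 20 ← allylic alcohol 14: its C4 β-hydroxyl steers the epoxide to the β face and is then oxidised and methylenated. C2 is added by methylenation and hydroboration of the C3 formyl group of cycloadduct 9.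
3. Feature carrying the strategy: the six-membered ring bears carbon substituents on four adjacent atoms (C7, C7a, C3a, C4) and oxygen on the other two (C5, C6). With C4 read as a carbinol and C5–C6 as an alkene, the ring is a cyclohexene that a 1-oxy-4-isopropyl (E,E)-butadiene and an (E)-disubstituted enal assemble in one [4+2] step. The alkene geometry of the enal becomes the trans C3a/C7a fusion before the cyclopentanone exists.
4. 9 ← diene 4 + enal 8 (six-membered ring first, four stereocentres). 4 ← isovaleraldehyde 1 and formyl ylide 2; 8 ← (Z)-but-2-ene-1,4-diol 5.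

Key step: step 5

Convention: the locants of the final hydrindane (C1, C2, C3, C3a, C4–C7, C7a) are used for all intermediates; β is the ring face that carries the C7 isopropyl group, α the opposite face.

Assumption: the sense of induction in step 5 is taken from the formyl C–H···O binding model of oxazaborolidinium-bound enals, under which the (S)-catalyst leaves the Re face of C-α open. The (R)-catalyst is therefore specified; the other catalyst enantiomer would be used should the sense prove reversed.

**Route**

Step 1
Reactants: 1 isovaleraldehyde; 2 (triphenylphosphoranylidene)acetaldehyde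
Product: 3 (E)-5-methylhex-2-enal
Conditions: ylide as the limiting reagent (0.95 equiv), toluene, 80 °C
Reagents that add atoms: none
Why: Wittig olefination with the stabilised formyl ylide should give the (E)-enal, and keeping the ylide limiting suppresses a second homologation of the less electrophilic product.

Step 2
Reactants: 3 (E)-5-methylhex-2-enal
Product: 4 (1E,3E)-1-(tert-butyldimethylsilyloxy)-5-methylhexa-1,3-diene
Conditions: TBSOTf, Et3N, Et2O, 0 °C to rt
Reagents that add atoms: tert-butyldimethylsilyl trifluoromethanesulfonate, CC(C)(C)[Si](C)(C)OS(=O)(=O)C(F)(F)F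
Why: Silyl dienol ether formation by soft enolisation (O-silylation of the s-trans enal, then γ-deprotonation) should give the 1E bond, and allylic strain from the isopropyl group disfavours the 3Z isomer; any isomer with a Z bond is inert in step 5 and is left behind there.

Step 3
Reactants: 5 (Z)-but-2-ene-1,4-diol
Product: 6 (Z)-4-(tert-butyldiphenylsilyloxy)but-2-en-1-ol
Conditions: diol in fourfold excess, TBDPSCl, imidazole, THF, 0 °C to rt
Reagents that add atoms: tert-butyl(chloro)diphenylsilane, CC(C)(C)[Si](Cl)(c1ccccc1)c1ccccc1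
Why: Statistical monosilylation of the symmetrical diol, used in excess, should give the mono-ether.

Step 4
Reactants: 6 (Z)-4-(tert-butyldiphenylsilyloxy)but-2-en-1-ol
Product: 8 (E)-4-(tert-butyldiphenylsilyloxy)but-2-enal, via Z-enal 7 (not isolated)
Conditions: pyridinium chlorochromate [C5H5NH][CrO3Cl], CH2Cl2, rt
Reagents that add atoms: none
Why: Chromate oxidation of the allylic alcohol gives the Z-enal, which should isomerise under the mildly acidic conditions to the thermodynamically favoured E-enal.

Step 5
Reactants: 4 (E,E)-silyloxy diene (tert-butyldimethylsilyl dienol ether with the isopropyl terminus); 8 (E)-enal (tert-butyldiphenylsilyl ether of the hydroxybutenal)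
Product: 9 endo Diels–Alder adduct (C5=C6 cyclohexene; C4 β-OTBS; C3a β-formyl; C7a α-CH2OTBDPS; C7 β-isopropyl)
Conditions: diene in twofold excess, (R)-tetrahydro-1-(2-methylphenyl)-3,3-diphenyl-1H,3H-pyrrolo[1,2-c][1,3,2]oxazaborole (20 mol%) protonated with HNTf2 (17 mol%), CH2Cl2, −78 °C; Et3N quench
Reagents that add atoms: none
Why: The protonated oxazaborolidine binds the formyl oxygen of 8 (B–O coordination reinforced by a formyl C–H···O contact), lowers the LUMO of the s-trans enal, and lets diene 4 add in a single, concerted but asynchronous [4+2] event in which the diene terminus remote from oxygen (C7) attacks the β-carbon (C7a) ahead of C4–C3a bond formation; the closest known reaction type is the oxazaborolidinium-catalysed enantioselective Diels–Alder reaction of enals with 1-oxygenated butadienes. The six-membered ring is closed by this cycloaddition, the two new σ-bonds C4–C3a and C7–C7a forming suprafacially on both partners and leaving the ring alkene at C5=C6. The (E,E)-diene geometry sets C4 and C7 cis, the (E)-dienophile geometry sets C3a and C7a trans, the endo transition state places the C3a formyl group cis to the C4 silyloxy and C7 isopropyl groups, and the catalyst, whose aryl group covers the Re face of C-α, fixes the absolute configuration by forcing the diene onto the Si face. The step has to be regioselective, endo-selective and face-selective: the 1-silyloxy donor (largest HOMO coefficient at C7) together with the coordinated formyl group should deliver the first two, and the (R)-catalyst the third. Diene isomers containing a Z bond cannot readily reach the s-cis conformation and should be left unreacted.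

Step 6
Reactants: 9 Diels–Alder adduct
Product: 10 C3a β-vinyl compound (C3=C2), otherwise as 9
Conditions: Ph3PCH3Br (1.3 equiv), KN(SiMe3)2 (1.2 equiv), THF, −78 to 0 °C
Reagents that add atoms: methyltriphenylphosphonium bromide (as its ylide), C[P+](c1ccccc1)(c1ccccc1)c1ccccc1.[Br-]
Why: Wittig methylenation by the non-stabilised ylide should be faster at −78 °C than deprotonation at C3a or loss of the β-silyloxy group, and the equatorial C3a configuration is in any case the favoured one.

Step 7
Reactants: 10 C3a β-vinyl compound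
Product: 12 primary alcohol (C3a β-CH2CH2OH; C2 hydroxyl), via B-alkyl-9-BBN 11 (not isolated)
Conditions: 9-BBN, THF, 0 °C to rt; then NaOH, H2O2, 0 °C
Reagents that add atoms: hydrogen peroxide, OO
Why: Hydroboration–oxidation with 9-BBN should be anti-Markovnikov and selective for the monosubstituted vinyl group over the hindered cis-disubstituted ring alkene, giving the one-carbon-extended C2 carbinol.

Step 8
Reactants: 12 primary alcohol
Product: 13 C2 tert-butyldiphenylsilyl ether (C1 and C2 OTBDPS, C4 β-OTBS)
Conditions: TBDPSCl, imidazole, CH2Cl2, rt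
Reagents that add atoms: tert-butyl(chloro)diphenylsilane, CC(C)(C)[Si](Cl)(c1ccccc1)c1ccccc1
Why: Silyl ether formation at the only free hydroxyl, an unhindered primary one, should be straightforward.

Step 9
Reactants: 13 C2 tert-butyldiphenylsilyl ether
Product: 14 C4 β-allylic alcohol (C1 and C2 OTBDPS)
Conditions: HF·pyridine, pyridine, THF, 0 °C to rt
Reagents that add atoms: none
Why: Selective desilylation should work because a tert-butyldimethylsilyl ether, even a secondary one, is cleaved far faster than primary tert-butyldiphenylsilyl ethers by buffered HF.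

Step 10
Reactants: 14 C4 β-allylic alcohol
Product: 15 5β,6β-epoxy-4β-ol
Conditions: VO(acac)2 (5 mol%), t-BuOOH, CH2Cl2, 0 °C to rt
Reagents that add atoms: tert-butyl hydroperoxide, CC(C)(C)OO
Why: In the vanadium-catalysed hydroxyl-directed epoxidation the pseudo-axial C4 β-alkoxide on vanadium should deliver the peroxide oxygen to the β face of C5=C6, setting C5 and C6 as the β-epoxide cis to the hydroxyl.

Step 11
Reactants: 15 5β,6β-epoxy-4β-ol
Product: 16 5β,6β-epoxy-4-ketone
Conditions: Dess–Martin periodinane, pyridine, CH2Cl2, rt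
Reagents that add atoms: none
Why: Dess–Martin oxidation of the secondary carbinol under buffered conditions should leave the epoxide and silyl ethers untouched.

Step 12
Reactants: 16 5β,6β-epoxy-4-ketone
Product: 17 vinyl epoxide (C4=CH2, 5β,6β-epoxide; C1 and C2 OTBDPS)
Conditions: Ph3PCH3Br, KN(SiMe3)2, THF, 0 °C to rt
Reagents that add atoms: methyltriphenylphosphonium bromide (as its ylide), C[P+](c1ccccc1)(c1ccccc1)c1ccccc1.[Br-]
Why: Wittig methylenation of an α,β-epoxy ketone is established chemistry, and C3a, the only enolisable stereocentre, already holds its side chain equatorial, so transient enolisation cannot scramble it.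

Step 13
Reactants: 17 vinyl epoxide
Product: 18 vinyl epoxide diol (C1 and C2 hydroxyl)
Conditions: Bu4NF, AcOH (1:1), THF, rt
Reagents that add atoms: none
Why: Fluoride desilylation buffered with acetic acid should remove both silyl ethers while keeping the medium too weakly basic for the C2 alkoxide to attack the vinyl epoxide.

Step 14
Reactants: 18 vinyl epoxide diol
Product: 20 dialdehyde (C1 and C2 formyl), via bis-alkoxysulfonium salt 19 (not isolated)
Conditions: (COCl)2, DMSO, CH2Cl2, −78 °C; then Et3N, −78 to −20 °C
Reagents that add atoms: none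
Why: In the Swern oxidation both hydroxyls are activated before base is added, so no hydroxy aldehyde exists to close to a lactol and over-oxidise to a lactone; the epimerisable C7a keeps its favoured equatorial formyl group.

Step 15
Reactants: 20 dialdehyde
Product: 21 trans-fused α-ketol (1β-hydroxy-2-oxo-4-methylidene-5β,6β-epoxy-7β-isopropylhydrindane; H-3a α, H-7a β)
Conditions: 2-(pentafluorophenyl)-6,7-dihydro-5H-pyrrolo[2,1-c][1,2,4]triazol-2-ium tetrafluoroborate (15 mol%), Et3N (15 mol%), CH2Cl2 (0.02 M), rt
Reagents that add atoms: none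
Why: In this NHC-catalysed intramolecular crossed benzoin (known for 1,5-dialdehydes) the carbene should add to the unhindered C2 formyl group while the α-branched C1 formyl group acts only as acceptor, 5-exo-trig attack of the acyl-anion equivalent closing C1–C2 to the C2 ketone; C1 should carry its hydroxyl pseudo-equatorial (β, cis to H-7a, turned away from C7), which is also the expected equilibrium outcome because the addition is reversible and C1–H is enolisable.

Step 16
Reactants: 21 trans-fused α-ketol
Product: 22 1β-acetate of 21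
Conditions: Ac2O, pyridine, DMAP (cat.), CH2Cl2, 0 °C
Reagents that add atoms: acetic anhydride, CC(=O)OC(C)=O
Why: Acetylation of the secondary α-ketol hydroxyl should be routine, with any C1 epimer expected to converge on the pseudo-equatorial acetate by enolisation.

Step 17
Reactants: 22 acetate of the epoxy ketol; 23 angelic acid
Product: 24 CNP0317011.1 (the target)
Conditions: angelic acid in fourfold excess premixed with Cs2CO3 (one equivalent) and 4 Å molecular sieves in DMF, then the epoxide, 50 °C
Reagents that add atoms: none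
Why: Carboxylate opening of the vinyl epoxide should follow the Fürst–Plattner rule, the angelate attacking the allylic C5 from the α face anti to the epoxide oxygen (SN2, inversion at C5, C6 retained) to give the trans-diaxial 5α-angelate/6β-alcohol directly, while the angelic acid–caesium angelate buffer supplies the proton for the C6 alkoxide and should avoid angelate-to-tiglate isomerisation.

**Compound list**

1 | isovaleraldehyde | CC(C)CC=O | starting material
2 | (triphenylphosphoranylidene)acetaldehyde | O=CC=P(c1ccccc1)(c1ccccc1)c1ccccc1 | starting material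
3 | (E)-5-methylhex-2-enal | CC(C)C/C=C/C=O | intermediate
4 | (1E,3E)-1-(tert-butyldimethylsilyloxy)-5-methylhexa-1,3-diene | CC(C)/C=C/C=C/O[Si](C)(C)C(C)(C)C | intermediate
5 | (Z)-but-2-ene-1,4-diol | OC/C=C\CO | starting material
6 | (Z)-4-(tert-butyldiphenylsilyloxy)but-2-en-1-ol | OC/C=C\CO[Si](c1ccccc1)(c1ccccc1)C(C)(C)C | intermediate
7 | (Z)-4-(tert-butyldiphenylsilyloxy)but-2-enal (not isolated) | O=C/C=C\CO[Si](c1ccccc1)(c1ccccc1)C(C)(C)C | intermediate
8 | (E)-4-(tert-butyldiphenylsilyloxy)but-2-enal | O=C/C=C/CO[Si](c1ccccc1)(c1ccccc1)C(C)(C)C | intermediate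
9 | Diels–Alder adduct: C4 β-OTBS, C3a β-CHO, C7a α-CH2OTBDPS, C7 β-iPr, C5=C6 | CC(C)(C)[Si](C)(C)O[C@@H]1[C@H](C=O)[C@@H](CO[Si](c2ccccc2)(c2ccccc2)C(C)(C)C)[C@H](C(C)C)C=C1 | intermediate
10 | C3a β-vinyl compound | CC(C)(C)[Si](C)(C)O[C@@H]1[C@H](C=C)[C@@H](CO[Si](c2ccccc2)(c2ccccc2)C(C)(C)C)[C@H](C(C)C)C=C1 | intermediate
11 | B-alkyl-9-BBN at C2 (not isolated) | CC(C)(C)[Si](C)(C)O[C@@H]1[C@H](CCB2C3CCCC2CCC3)[C@@H](CO[Si](c4ccccc4)(c4ccccc4)C(C)(C)C)[C@H](C(C)C)C=C1 | intermediate
12 | primary alcohol (C3a β-CH2CH2OH) | CC(C)(C)[Si](C)(C)O[C@@H]1[C@H](CCO)[C@@H](CO[Si](c2ccccc2)(c2ccccc2)C(C)(C)C)[C@H](C(C)C)C=C1 | intermediate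
13 | C2 tert-butyldiphenylsilyl ether (C4 β-OTBS) | CC(C)(C)[Si](C)(C)O[C@@H]1[C@H](CCO[Si](c2ccccc2)(c2ccccc2)C(C)(C)C)[C@@H](CO[Si](c2ccccc2)(c2ccccc2)C(C)(C)C)[C@H](C(C)C)C=C1 | intermediate
14 | C4 β-allylic alcohol (C1, C2 OTBDPS) | O[C@@H]1[C@H](CCO[Si](c2ccccc2)(c2ccccc2)C(C)(C)C)[C@@H](CO[Si](c2ccccc2)(c2ccccc2)C(C)(C)C)[C@H](C(C)C)C=C1 | intermediate
15 | 5β,6β-epoxy-4β-ol | O[C@@H]1[C@H](CCO[Si](c3ccccc3)(c3ccccc3)C(C)(C)C)[C@@H](CO[Si](c3ccccc3)(c3ccccc3)C(C)(C)C)[C@H](C(C)C)[C@@H]2O[C@H]12 | intermediate
16 | 5β,6β-epoxy-4-ketone | O=C1[C@H](CCO[Si](c3ccccc3)(c3ccccc3)C(C)(C)C)[C@@H](CO[Si](c3ccccc3)(c3ccccc3)C(C)(C)C)[C@H](C(C)C)[C@@H]2O[C@H]12 | intermediate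
17 | vinyl epoxide (C4=CH2; C1, C2 OTBDPS) | C=C1[C@H](CCO[Si](c3ccccc3)(c3ccccc3)C(C)(C)C)[C@@H](CO[Si](c3ccccc3)(c3ccccc3)C(C)(C)C)[C@H](C(C)C)[C@@H]2O[C@H]12 | intermediate
18 | vinyl epoxide diol | C=C1[C@H](CCO)[C@@H](CO)[C@H](C(C)C)[C@@H]2O[C@H]12 | intermediate
19 | bis(alkoxydimethylsulfonium) dichloride of 18 (not isolated) | C=C1[C@H](CCO[S+](C)C)[C@@H](CO[S+](C)C)[C@H](C(C)C)[C@@H]2O[C@H]12.[Cl-].[Cl-] | intermediate
20 | dialdehyde (C1 and C2 formyl) | C=C1[C@H](CC=O)[C@@H](C=O)[C@H](C(C)C)[C@@H]2O[C@H]12 | intermediate
21 | trans-fused α-ketol (1β-OH, 2-oxo) | C=C1[C@@H]2CC(=O)[C@H](O)[C@H]2[C@H](C(C)C)[C@@H]3O[C@H]13 | intermediate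
22 | 1β-acetate | C=C1[C@@H]2CC(=O)[C@H](OC(C)=O)[C@H]2[C@H](C(C)C)[C@@H]3O[C@H]13 | intermediate
23 | angelic acid | C/C=C(/C)C(=O)O | starting material
24 | CNP0317011.1, (1R,3aR,5S,6S,7S,7aR)-1-acetoxy-6-hydroxy-4-methylidene-2-oxo-7-(propan-2-yl)octahydro-1H-inden-5-yl (2Z)-2-methylbut-2-enoate | C=C1[C@@H]2CC(=O)[C@H](OC(C)=O)[C@H]2[C@H](C(C)C)[C@H](O)[C@H]1OC(=O)/C(C)=C\C | target

**Step count and risks**

Total steps: 17. Longest linear sequence: 15 (steps 1, 2 and 5–17).

Steps most likely to fail:

Step 5. The 4-isopropyl diene terminus may react too slowly with the β-substituted enal, so that desilylation or vinylogous Mukaiyama-type addition of the dienol ether takes over and endo or facial selectivity erodes. The fallback sets out from 3 and 8 and returns at 14. Enal 3 is converted with isopropenyl acetate and catalytic TsOH into the acid-tolerant dienyl acetate (1E,3E)-5-methylhexa-1,3-dien-1-yl acetate F1. F1 and 8 are combined under iminium catalysis (CH3NO2–H2O), using the enantiomer of 5-benzyl-2,2,3-trimethylimidazolidin-4-one hydrochloride whose benzyl group covers the Re face of C-α, to give the C4-acetoxy adduct F2. Wittig methylenation gives the vinyl acetate F3. 9-BBN followed by NaOH/H2O2, which also saponifies the acetate, gives the C4,C2-diol F4. Silylation of the primary hydroxyl alone (TBDPSCl, imidazole, 0 °C) gives 14.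

Step 15. The carbene may add to the hindered C1 formyl group, or the α-ketol may isomerise or oligomerise, giving regio- and epimer mixtures. The fallback sets out from 18 and returns at 21; it fixes C2 as the only acyl-level carbon. Imidazole-buffered iodination (I2, PPh3, 0 °C) of the unbranched C2 carbinol gives the iodo alcohol F5. Kornblum displacement (NaNO2, phloroglucinol, DMSO) gives the nitro alcohol F6. Dess–Martin oxidation gives the nitro aldehyde F7. An Et3N-catalysed intramolecular Henry reaction closes C1–C2 to the cyclic β-nitro alcohol F8. A Nef reaction (nitronate formed with K2CO3 in MeOH, then buffered potassium peroxymonosulfate KHSO5, 0 °C) gives 21.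

Step 17. The angelate may attack the exocyclic methylene (SN2′) or C6, or may isomerise to tiglate if the opening has to be forced. The fallback sets out from 22 and returns at 24. Dilute HClO4 in THF–H2O at 0 °C opens the epoxide by axial attack of water at the allylic C5 to give the trans-diaxial 5α,6β-diol F9. The less hindered allylic C5 hydroxyl is then acylated with the mixed anhydride of angelic acid and 2,4,6-trichlorobenzoyl chloride (Et3N, toluene, 80 °C, no DMAP; Yamaguchi conditions), the C6 hydroxyl being screened by the neighbouring isopropyl group, to give 24.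

**Further compounds**

F1 | step 5 | (1E,3E)-5-methylhexa-1,3-dien-1-yl acetate | CC(C)/C=C/C=C/OC(C)=O
F2 | step 5 | C4 β-acetoxy Diels–Alder adduct (C3a β-CHO, C7a α-CH2OTBDPS, C7 β-iPr) | CC(=O)O[C@@H]1[C@H](C=O)[C@@H](CO[Si](c2ccccc2)(c2ccccc2)C(C)(C)C)[C@H](C(C)C)C=C1
F3 | step 5 | C4 β-acetoxy C3a β-vinyl compound | CC(=O)O[C@@H]1[C@H](C=C)[C@@H](CO[Si](c2ccccc2)(c2ccccc2)C(C)(C)C)[C@H](C(C)C)C=C1
F4 | step 5 | C4 β-hydroxy C2-hydroxy diol (C1 OTBDPS) | O[C@@H]1[C@H](CCO)[C@@H](CO[Si](c2ccccc2)(c2ccccc2)C(C)(C)C)[C@H](C(C)C)C=C1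
F5 | step 15 | C2 iodide, C1 alcohol (vinyl epoxide) | C=C1[C@H](CCI)[C@@H](CO)[C@H](C(C)C)[C@@H]2O[C@H]12
F6 | step 15 | C2 nitro compound, C1 alcohol | C=C1[C@H](CC[N+](=O)[O-])[C@@H](CO)[C@H](C(C)C)[C@@H]2O[C@H]12
F7 | step 15 | C2 nitro compound, C1 aldehyde | C=C1[C@H](CC[N+](=O)[O-])[C@@H](C=O)[C@H](C(C)C)[C@@H]2O[C@H]12
F8 | step 15 | cyclic β-nitro alcohol (1β-OH, 2-nitro, C2 epimers) | C=C1[C@@H]2CC([N+](=O)[O-])[C@H](O)[C@H]2[C@H](C(C)C)[C@@H]3O[C@H]13
F9 | step 17 | 5α,6β-diol 1β-acetate | C=C1[C@@H]2CC(=O)[C@H](OC(C)=O)[C@H]2[C@H](C(C)C)[C@H](O)[C@H]1O
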